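**Retrosynthetic overview**
- C6–C7 (sp–sp): Cadiot–Chodkiewicz coupling of 2-(heptadec-16-yn-1-yl)furan with 6-bromohex-5-ynoic acid (from hex-5-ynoic acid).
- C8–C9: alkylation of lithium acetylide with 2-(15-bromopentadecyl)furan, made from 15-(furan-2-yl)pentadecan-1-ol.
- Key disconnection C22–C23: crossed aldol (Claisen–Schmidt) condensation of furfural with 14-hydroxytetradecan-2-one; the enone C=C and C=O are then removed (hydrogenation, Wolff–Kishner).
- C19–C20: the hydroxy ketone comes from ethyl acetoacetate and 11-bromoundecan-1-ol (acetoacetic ester synthesis).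
- Rings: the only ring, the furan, is never built; it enters intact with furfural, so there is no ring-forming step.

Assumption: the target, 23-(furan-2-yl)tricosa-5,7-diynoic acid, has no stereocentre or stereogenic double bond, so "single enantiomer" reduces to the constitution as drawn.

**Step 1**
Reactants: 1 ethyl acetoacetate; 2 11-bromoundecan-1-ol
Product: 3 ethyl 2-acetyl-13-hydroxytridecanoate (racemic)
Conditions: NaOEt (1.4 equiv), 1 (1.5 equiv), NaI (cat.), EtOH, reflux, 16 h
Reagents that add atoms: none
Why: Acetoacetic ester alkylation, an SN2 reaction of the stabilised sodium enolate (pKa about 11, formed selectively beside the free alcohol, pKa about 16) with the primary bromide; the new stereocentre is racemic and is destroyed in step 2.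

**Step 2**
Reactants: 3 ethyl 2-acetyl-13-hydroxytridecanoate
Product: 5 14-hydroxytetradecan-2-one, via 2-acetyl-13-hydroxytridecanoic acid 4 (not isolated)
Conditions: 5% aq. NaOH, rt to 50 °C; then dil. H2SO4 to pH 2, 70 °C until CO2 evolution stops
Reagents that add atoms: none
Why: Ketonic hydrolysis of an acetoacetic ester: saponification, then thermal decarboxylation of the β-keto acid through its cyclic six-membered transition state gives the methyl ketone.

**Step 3**
Reactants: 5 14-hydroxytetradecan-2-one; 6 furfural
Product: 8 (E)-1-(furan-2-yl)-15-hydroxypentadec-1-en-3-one, via β-hydroxy ketone aldol adduct 7 (not isolated)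
Conditions: 6 (1.05 equiv), 10% aq. NaOH (0.5 equiv), EtOH, 0 °C to rt, 12 h
Reagents that add atoms: none
Why: Crossed aldol (Claisen–Schmidt) condensation: furfural cannot enolise, hydroxide-mediated condensation of a methyl alkyl ketone takes place at the methyl group, and E1cB dehydration to the conjugated (E)-enone drives the reversible aldol forward; the racemic carbinol centre of 7 is lost on dehydration and the alkene geometry is erased in step 4.

**Step 4**
Reactants: 8 (E)-1-(furan-2-yl)-15-hydroxypentadec-1-en-3-one
Product: 9 1-(furan-2-yl)-15-hydroxypentadecan-3-one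
Conditions: H2 (1 atm), 5% Pd/C, EtOAc, rt, stopped after 1.0 equiv H2
Reagents that add atoms: none
Why: Chemoselective catalytic hydrogenation: the conjugated exocyclic C=C is saturated far faster on palladium than the aromatic furan or the ketone, and no stereocentre is formed.

**Step 5**
Reactants: 9 1-(furan-2-yl)-15-hydroxypentadecan-3-one
Product: 11 15-(furan-2-yl)pentadecan-1-ol, via hydrazone 10 (not isolated)
Conditions: N2H4·H2O (4 equiv), KOH (4 equiv), diethylene glycol, 130 °C, then distil to 195–200 °C, 4 h
Reagents that add atoms: none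
Why: Wolff–Kishner reduction (Huang-Minlon procedure): the hydrazone loses N2 under hot base to turn C=O into CH2, and both the furan and the primary alcohol are stable to KOH.

**Step 6**
Reactants: 11 15-(furan-2-yl)pentadecan-1-ol
Product: 12 2-(15-bromopentadecyl)furan
Conditions: CBr4 (1.3 equiv), PPh3 (1.4 equiv), CH2Cl2, 0 °C to rt
Reagents that add atoms: carbon tetrabromide, BrC(Br)(Br)Br
Why: Appel reaction: bromide displaces the alkoxyphosphonium leaving group by SN2 under neutral conditions that leave the acid-sensitive furan untouched.

**Step 7**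
Reactants: 12 2-(15-bromopentadecyl)furan
Product: 13 2-(heptadec-16-yn-1-yl)furan
Conditions: LiC≡CH·H2NCH2CH2NH2 (2 equiv), DMSO/THF, 10 °C to rt
Reagents that add atoms: lithium acetylide (used as its ethylenediamine complex), [Li+].[C-]#C
Why: SN2 alkylation of lithium acetylide with an unhindered primary bromide in a dipolar aprotic solvent gives the terminal alkyne cleanly, with little elimination.

**Step 8**
Reactants: 14 hex-5-ynoic acid
Product: 15 6-bromohex-5-ynoic acid
Conditions: NBS (1.1 equiv), AgNO3 (10 mol %), acetone, rt, dark
Reagents that add atoms: N-bromosuccinimide, O=C1CCC(=O)N1Br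
Why: Silver-catalysed electrophilic bromination of a terminal alkyne (through the silver acetylide) gives the 1-bromoalkyne and tolerates the free carboxylic acid; it is done on this fragment because NBS would attack the furan of the other one.

**Step 9**
Reactants: 13 2-(heptadec-16-yn-1-yl)furan; 15 6-bromohex-5-ynoic acid
Product: 16 23-(furan-2-yl)tricosa-5,7-diynoic acid
Conditions: CuCl (10 mol %), NH2OH·HCl (30 mol %), 70% aq. EtNH2, MeOH/THF, 0 °C to rt, 15 added dropwise, dark; cold aq. citric acid work-up
Reagents that add atoms: none
Why: Cadiot–Chodkiewicz coupling: the cuprous acetylide of 13 reacts with the bromoalkyne to give the unsymmetrical 1,3-diyne, hydroxylamine keeps the copper monovalent to suppress Glaser homocoupling, and the acid travels as its ethylammonium salt.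

**Compound list**
1 | ethyl acetoacetate | CCOC(=O)CC(C)=O | starting material
2 | 11-bromoundecan-1-ol | OCCCCCCCCCCCBr | starting material
3 | ethyl 2-acetyl-13-hydroxytridecanoate (racemic) | CCOC(=O)C(C(C)=O)CCCCCCCCCCCO | intermediate
4 | 2-acetyl-13-hydroxytridecanoic acid (racemic, not isolated) | OC(=O)C(C(C)=O)CCCCCCCCCCCO | intermediate
5 | 14-hydroxytetradecan-2-one | CC(=O)CCCCCCCCCCCCO | intermediate
6 | furfural (furan-2-carbaldehyde) | O=Cc1ccco1 | starting material
7 | 1-(furan-2-yl)-1,15-dihydroxypentadecan-3-one (racemic aldol adduct, not isolated) | OC(CC(=O)CCCCCCCCCCCCO)c1ccco1 | intermediate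
8 | (E)-1-(furan-2-yl)-15-hydroxypentadec-1-en-3-one | O=C(/C=C/c1ccco1)CCCCCCCCCCCCO | intermediate
9 | 1-(furan-2-yl)-15-hydroxypentadecan-3-one | O=C(CCc1ccco1)CCCCCCCCCCCCO | intermediate
10 | hydrazone of 9, 14-(furan-2-yl)-12-hydrazinylidenetetradecan-1-ol (not isolated) | NN=C(CCc1ccco1)CCCCCCCCCCCCO | intermediate
11 | 15-(furan-2-yl)pentadecan-1-ol | OCCCCCCCCCCCCCCCc1ccco1 | intermediate
12 | 2-(15-bromopentadecyl)furan | BrCCCCCCCCCCCCCCCc1ccco1 | intermediate
13 | 2-(heptadec-16-yn-1-yl)furan | C#CCCCCCCCCCCCCCCCc1ccco1 | intermediate
14 | hex-5-ynoic acid | OC(=O)CCCC#C | starting material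
15 | 6-bromohex-5-ynoic acid | OC(=O)CCCC#CBr | intermediate
16 | 23-(furan-2-yl)tricosa-5,7-diynoic acid (achiral) | O=C(O)CCCC#CC#CCCCCCCCCCCCCCCCc1ccco1 | target

**Step count**
Total steps: 9. Longest linear sequence: 8 (steps 1–7 and 9); step 8 is a one-step side branch.

**Steps most likely to fail, with fallbacks**

Step 3 may give some branched enone from condensation at the methylene, or a bis-furfurylidene product. The fallback sets out from 2 and comes back at 8. The dianion of commercial dimethyl (2-oxopropyl)phosphonate (NaH, then n-BuLi, THF, 0 °C; 2.2 equiv, one of which is spent on the hydroxyl of 2) is alkylated at its terminal carbon by 2 to give dimethyl (14-hydroxy-2-oxotetradecyl)phosphonate F1. Horner–Wadsworth–Emmons olefination of F1 with furfural 6 (LiCl, DBU, MeCN, rt) then forms the C=C only at the phosphonate carbon and gives 8.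

Step 4 may over-reduce the furan or the ketone. The fallback sets out from 8, bypasses 9 and comes back at 11. Condensation of 8 with p-toluenesulfonyl hydrazide (EtOH, rt) gives the tosylhydrazone of 8, N'-[(1E)-1-(furan-2-yl)-15-hydroxypentadec-1-en-3-ylidene]-4-methylbenzenesulfonohydrazide F2. Reduction with catecholborane (3 equiv, CHCl3, 0 °C), then NaOAc·3H2O at reflux, removes the carbonyl with alkene transposition and gives (E)-15-(furan-2-yl)pentadec-13-en-1-ol F3. Diimide (p-toluenesulfonyl hydrazide, NaOAc, DME/H2O, reflux) saturates this isolated alkene without touching the furan and gives 11.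

Step 9 may suffer homocoupling or loss of the sensitive bromo acid 15. The fallback sets out from 13 and comes back at 16 with the coupling polarity reversed. Alkyne 13 is deprotonated selectively at the acetylenic C–H (n-BuLi, THF, −78 °C) and quenched with NBS (1.0 equiv) to give 2-(17-bromoheptadec-16-yn-1-yl)furan F4. F4 is then coupled under the CuCl/NH2OH·HCl/EtNH2 conditions with an excess of cheap hex-5-ynoic acid 14; the diacid and neutral homodimers are removed by extraction and the product is 16.

**Further compounds**
F1 | step 3 | dimethyl (14-hydroxy-2-oxotetradecyl)phosphonate | COP(=O)(OC)CC(=O)CCCCCCCCCCCCO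
F2 | step 4 | N'-[(1E)-1-(furan-2-yl)-15-hydroxypentadec-1-en-3-ylidene]-4-methylbenzenesulfonohydrazide (tosylhydrazone of 8) | Cc1ccc(cc1)S(=O)(=O)NN=C(/C=C/c1ccco1)CCCCCCCCCCCCO
F3 | step 4 | (E)-15-(furan-2-yl)pentadec-13-en-1-ol | OCCCCCCCCCCCC/C=C/Cc1ccco1
F4 | step 9 | 2-(17-bromoheptadec-16-yn-1-yl)furan | BrC#CCCCCCCCCCCCCCCCc1ccco1
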